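The route rests on the C9–C10 disconnection. The homoallylic alcohol C9(OH)–C10–C11(=C20H2), which joins the cyclohexane to the ten-membered ring, is the retron of an intramolecular Nozaki–Hiyama allylation: an allylchromium generated at C20 of a cyclohexenylmethyl bromide adds through C10 to a C9 aldehyde held on the finished γ-lactone. One operation closes the ten-membered ring, moves the olefin to the exocyclic C11=C20 position and sets C9 and C10. The precursor is a seco-compound assembled from a dione-derived cyclohexene (C2 by Pd catalysis, C1/C14 by CBS desymmetrisation) and an L-erythrulose-derived lactone through a B-alkyl Suzuki coupling; a temporary O2/O14 p-methoxybenzylidene acetal steers the closure.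

Key step: step 18

Locants: C1–C20 are the briarane locants of the target. C1 is the methyl-bearing ring-fusion carbon, C2–C9 the remaining ten-ring carbons (C5=C6 olefin, C7 O-lactone, C8 carbinol), C10 the ring-fusion CH, C11(=C20H2)–C14 the rest of the cyclohexane; C15, C16 and C18 are the methyls on C1, C5 and C17, and C19 is the lactone carbonyl.

The DACH-phenyl bis(diphenylphosphinobenzamide) ligand enantiomer that gives the (R)-ether at C2 in step 2 is chosen by trial.

Step 1
Reactants: 1 4-methoxybenzyl alcohol
Product: 3 4-methoxybenzyloxyallene, via propargyl ether 2 (not isolated)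
Conditions: NaH, THF, 0 °C; propargyl bromide, rt; then KOtBu (0.3 equiv), rt
Reagents that add atoms: propargyl bromide C#CCBr
Why: Williamson etherification followed by base-mediated propargyl-to-allenyl ether isomerisation; no stereocentre is formed.

Step 2
Reactants: 4 2-methylcyclohexane-1,3-dione; 3 4-methoxybenzyloxyallene
Product: 5 2-[(1R)-1-(4-methoxybenzyloxy)prop-2-enyl]-2-methylcyclohexane-1,3-dione
Conditions: Pd2(dba)3·CHCl3 (2.5 mol %), DACH-phenyl bis(diphenylphosphinobenzamide) ligand (7.5 mol %, the enantiomer that delivers the (R)-ether), PhCO2H (10 mol %), CH2Cl2, rt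
Reagents that add atoms: none
Why: Pd-catalysed asymmetric addition of a 1,3-dicarbonyl pronucleophile to an alkoxyallene (hydropalladation to a 1-alkoxy-π-allyl complex that is attacked at its oxygen-bearing terminus) should install the 1-alkoxyallyl group on the future C1, with C2 set by the chiral ligand.

Step 3
Reactants: 5 2-[(1R)-1-(4-methoxybenzyloxy)prop-2-enyl]-2-methylcyclohexane-1,3-dione
Product: 6 (2R,3S)-3-hydroxy-2-[(1R)-1-(4-methoxybenzyloxy)prop-2-enyl]-2-methylcyclohexanone
Conditions: (R)-2-methyl-CBS-oxazaborolidine (20 mol %), catecholborane (1.5 equiv), toluene, −78 °C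
Reagents that add atoms: none
Why: Corey–Bakshi–Shibata reduction used as a desymmetrisation: the catalyst (quaternary C1 as the large group) should give the (S)-carbinol at C14, while hydride attack anti to the bulkier alkoxyallyl group selects the carbonyl that places OH cis to that group and so fixes C1; catecholborane at −78 °C should leave the vinyl group untouched.

Step 4
Reactants: 6 (2R,3S)-3-hydroxy-2-[(1R)-1-(4-methoxybenzyloxy)prop-2-enyl]-2-methylcyclohexanone
Product: 7 O2/O14 p-methoxybenzylidene acetal ketone (cis-fused 1,3-benzodioxin-5-one)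
Conditions: DDQ (1.2 equiv), 4 Å MS, CH2Cl2, 0 °C
Reagents that add atoms: none
Why: DDQ oxidises the PMB ether to an oxocarbenium ion that the syn-1,3 C14 hydroxyl traps (oxidative acetalisation), giving the cis-fused dioxane with aryl, vinyl and C13 equatorial at the thermodynamically controlled acetal carbon.

Step 5
Reactants: 7 O2/O14 p-methoxybenzylidene acetal ketone
Product: 10 α-methylene ketone (C11=C20H2 enone), via Mannich base 8 (not isolated), via ammonium iodide 9 (not isolated)
Conditions: LiHMDS, THF, −78 °C; dimethylmethyleneiminium iodide, −78 °C → rt; MeI, CH2Cl2, rt; DBU, rt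
Reagents that add atoms: dimethylmethyleneiminium iodide (Eschenmoser's salt) C=[N+](C)C.[I-]
Why: Only C11 is enolisable, so the lithium enolate undergoes a regiospecific Mannich reaction, and N-methylation followed by E1cB elimination completes the α-methylenation.

Step 6
Reactants: 10 α-methylene ketone
Product: 11 allylic alcohol (C10 carbinol epimers with C11=C20H2)
Conditions: NaBH4, CeCl3·7H2O, MeOH, −78 °C
Reagents that add atoms: none
Why: Luche reduction delivers hydride 1,2 to the enone; the configuration of the new C10 carbinol is irrelevant because C10 becomes sp2 in step 7.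

Step 7
Reactants: 11 allylic alcohol
Product: 12 primary allylic alcohol (C20 hydroxymethyl on C11 with C10=C11 olefin)
Conditions: Ph3SiOReO3 (5 mol %), Et2O, 0 °C
Reagents that add atoms: none
Why: Re(VII)-catalysed 1,3-transposition of an allylic alcohol ([3,3] shift of the allyl perrhenate) should run downhill to the trisubstituted endocyclic olefin and the unhindered primary alcohol.

Step 8
Reactants: 13 L-erythrulose
Product: 14 3,4-O-isopropylidene-L-erythrulose
Conditions: 2,2-dimethoxypropane, TsOH (cat.), acetone, rt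
Reagents that add atoms: 2,2-dimethoxypropane COC(C)(C)OC
Why: Acid-catalysed acetonide formation on the terminal 3,4-diol (five-membered dioxolane favoured); C7 is taken unchanged from the chiral pool.

Step 9
Reactants: 14 3,4-O-isopropylidene-L-erythrulose
Product: 15 1-O-(tert-butyldiphenylsilyl)-3,4-O-isopropylidene-L-erythrulose
Conditions: TBDPSCl, imidazole, DMF, 0 °C → rt
Reagents that add atoms: tert-butyldiphenylsilyl chloride CC(C)(C)[Si](Cl)(c1ccccc1)c1ccccc1
Why: Silylation of the remaining primary alcohol; the bulky, weakly basic silyl ether keeps O9 from competing as a chelating group in step 10.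

Step 10
Reactants: 15 1-O-(tert-butyldiphenylsilyl)-3,4-O-isopropylidene-L-erythrulose
Product: 16 methyl (3R)-4-(tert-butyldiphenylsilyloxy)-3-[(4S)-2,2-dimethyl-1,3-dioxolan-4-yl]-3-hydroxy-2-methylbutanoate (C17 epimers)
Conditions: methyl propionate, LDA, THF, −78 °C; MgBr2·OEt2; then 15, −78 °C
Reagents that add atoms: methyl propionate CCC(=O)OC
Why: Aldol addition of the ester enolate under Cram-chelate control: Mg(II) bridges the C8 carbonyl and the dioxolane oxygen on C7 and the enolate attacks anti to C6, setting C8, while C17 forms as an epimer mixture that is set in step 11.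

Step 11
Reactants: 16 methyl (3R)-4-(tert-butyldiphenylsilyloxy)-3-[(4S)-2,2-dimethyl-1,3-dioxolan-4-yl]-3-hydroxy-2-methylbutanoate (C17 epimers)
Product: 18 (3R,4R,5S)-4-[(tert-butyldiphenylsilyloxy)methyl]-4-hydroxy-5-(hydroxymethyl)-3-methyloxolan-2-one, via lactone diol C17-epimer mixture 17 (not isolated)
Conditions: CSA (cat.), MeOH, rt; Et3N, concentrate; DBU (0.3 equiv), toluene, 80 °C
Reagents that add atoms: none
Why: Acid-catalysed transacetalisation frees the C6/C7 diol and the C7 hydroxyl closes the γ-lactone; DBU should then equilibrate the only enolisable centre, C17, to the thermodynamically favoured epimer with C18 trans to the bulky C9H2OSi group (all three ring carbon substituents mutually trans).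

Step 12
Reactants: 18 (3R,4R,5S)-4-[(tert-butyldiphenylsilyloxy)methyl]-4-hydroxy-5-(hydroxymethyl)-3-methyloxolan-2-one
Product: 19 lactone aldehyde (C6 = CHO)
Conditions: Dess–Martin periodinane, NaHCO3, CH2Cl2, 0 °C
Reagents that add atoms: none
Why: Dess–Martin oxidation of the primary alcohol; the tertiary C8 hydroxyl cannot be oxidised.

Step 13
Reactants: 19 lactone aldehyde
Product: 20 (3R,4R,5S)-4-[(tert-butyldiphenylsilyloxy)methyl]-4-hydroxy-5-[(Z)-2-iodoprop-1-enyl]-3-methyloxolan-2-one
Conditions: EtPPh3I, n-BuLi, THF, rt; I2, −78 °C; NaHMDS, −20 °C; then 19, −78 °C (2.5 equiv of ylide)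
Reagents that add atoms: ethyltriphenylphosphonium iodide CC[P+](c1ccccc1)(c1ccccc1)c1ccccc1.[I-]; iodine II
Why: Stork–Zhao olefination with the α-iodo ylide should give the (Z)-2-iodoalkene (I cis to C7) under kinetic control; excess ylide covers the free tertiary OH, and any base-induced epimerisation at C7 converges on the wanted trans arrangement.

Step 14
Reactants: 12 primary allylic alcohol; 20 (3R,4R,5S)-4-[(tert-butyldiphenylsilyloxy)methyl]-4-hydroxy-5-[(Z)-2-iodoprop-1-enyl]-3-methyloxolan-2-one
Product: 22 seco-diol (C4–C5 joined with Z-C5=C6 plus C20-OH plus C9-OTBDPS), via B-alkyl-9-BBN borane 21 (not isolated)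
Conditions: 12, 9-BBN dimer, THF, rt; then aq. Cs2CO3, 20, Pd(dppf)Cl2 (10 mol %), AsPh3, DMF, rt
Reagents that add atoms: none
Why: B-alkyl Suzuki–Miyaura coupling: 9-BBN adds anti-Markovnikov to the monosubstituted vinyl group only (the trisubstituted ring olefin is inert) and Pd couples the primary alkylborane with the vinyl iodide with retention, giving the Z-trisubstituted C5=C6 olefin.

Step 15
Reactants: 22 seco-diol
Product: 23 seco-triol (C20-OH and C9-OH and C8-OH)
Conditions: TBAF, AcOH (1:1), THF, rt
Reagents that add atoms: none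
Why: Fluoride cleavage of the primary silyl ether, buffered with acetic acid to suppress base-induced translactonisation by the liberated C9 hydroxyl.

Step 16
Reactants: 23 seco-triol
Product: 24 allylic bromide (C20-Br)
Conditions: NBS, Me2S, CH2Cl2, −20 °C; then 23, −20 → 0 °C
Reagents that add atoms: N-bromosuccinimide O=C1CCC(=O)N1Br
Why: Corey–Kim halogenation: the alkoxysulfonium salt is displaced by bromide only at the allylic C20 position, so the neopentyl primary and the tertiary alcohol are returned unchanged.

Step 17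
Reactants: 24 allylic bromide
Product: 25 bromo aldehyde (C9 = CHO)
Conditions: Dess–Martin periodinane, NaHCO3, CH2Cl2, 0 °C
Reagents that add atoms: none
Why: Dess–Martin oxidation of the only remaining primary alcohol to the non-enolisable α-hydroxy aldehyde under neutral conditions that tolerate the allylic bromide.

Step 18
Reactants: 25 bromo aldehyde
Product: 27 macrocyclic acetal diol (trans-fused ten-membered ring with C11=C20H2 and 9-OH), via allylchromium(III) species 26 (not isolated)
Conditions: CrCl2 (10 equiv), 4 Å MS, THF (2 mM), rt, slow addition of 25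
Reagents that add atoms: none
Why: CrCl2 reduces the allylic bromide to the η1-allylchromium(III) 26, which adds through its γ-carbon C10 to the chromium-bound C9 aldehyde in a six-membered chair transition state, transposing the olefin to the exocyclic C11=C20 position. The closest known reaction type is the intramolecular Nozaki–Hiyama (Cr-mediated Barbier) allylation used to close medium and large carbocycles. The ten-membered ring closes by 10-exo-trig attack on the aldehyde (O9 stays outside the ring) combined with SE2′ reaction of the allyl unit. C9 is controlled by the chair: the allylchromium is E-configured (C1 trans to C20) and the aldehyde substituent C8 is equatorial, which gives the 9,10-anti relationship. C10 is controlled by the temporary dioxane, which locks the cyclohexene half-chair (C15 axial, tether carbon C2 equatorial, O14 axial) and fixes the C1–C2 rotamer so that C3 points to the β-face while axial O14 screens the α-face, so the new bond should form cis to C15 (trans ring fusion). The step needs γ- over α-attack (intrinsic to allylchromium; α-attack would give a twelve-membered ring) and cyclisation over oligomerisation (high dilution, slow addition); lactone, acetal and tertiary OH are tolerated by Cr(II).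

Step 19
Reactants: 27 macrocyclic acetal diol
Product: 28 tetraol (2-OH and 8-OH and 9-OH and 14-OH)
Conditions: AcOH/THF/H2O (3:1:1), 40 °C
Reagents that add atoms: none
Why: Mild aqueous acid hydrolysis of the p-methoxybenzylidene acetal, the most acid-labile group present, releases the C2 and C14 hydroxyls.

Step 20
Reactants: 28 tetraol
Product: 29 CNP0187723.2 (2,9,14-triacetate with free 8-OH)
Conditions: Ac2O, DMAP, pyridine, CH2Cl2, rt
Reagents that add atoms: acetic anhydride CC(=O)OC(C)=O
Why: DMAP-catalysed acetylation of the three secondary alcohols at C2, C9 and C14; the hindered tertiary C8 hydroxyl should remain free under these conditions.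

Compound list
1 | 4-methoxybenzyl alcohol | OCc1ccc(OC)cc1 | starting material
2 | 4-methoxybenzyl propargyl ether | C#CCOCc1ccc(OC)cc1 | intermediate
3 | 4-methoxybenzyloxyallene | C=C=COCc1ccc(OC)cc1 | intermediate
4 | 2-methylcyclohexane-1,3-dione | CC1C(=O)CCCC1=O | starting material
5 | 2-[(1R)-1-(4-methoxybenzyloxy)prop-2-enyl]-2-methylcyclohexane-1,3-dione | C=C[C@@H](OCc1ccc(OC)cc1)C1(C)C(=O)CCCC1=O | intermediate
6 | (2R,3S)-3-hydroxy-2-[(1R)-1-(4-methoxybenzyloxy)prop-2-enyl]-2-methylcyclohexanone (OH cis to the alkoxyallyl group) | C=C[C@@H](OCc1ccc(OC)cc1)[C@]1(C)C(=O)CCC[C@@H]1O | intermediate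
7 | O2/O14 p-methoxybenzylidene acetal ketone: cis-fused 2-(4-methoxyphenyl)-4a-methyl-4-vinylhexahydro-1,3-benzodioxin-5-one, aryl and vinyl equatorial, H-2/H-4/H-8a all cis, C10 ketone | COc1ccc(cc1)[C@@H]1O[C@H](C=C)[C@]2(C)C(=O)CCC[C@@H]2O1 | intermediate
8 | Mannich base: 7 with CH2NMe2 at C11 | COc1ccc(cc1)[C@@H]1O[C@H](C=C)[C@]2(C)C(=O)C(CN(C)C)CC[C@@H]2O1 | intermediate
9 | trimethylammonium iodide of 8 | COc1ccc(cc1)[C@@H]1O[C@H](C=C)[C@]2(C)C(=O)C(C[N+](C)(C)C)CC[C@@H]2O1.[I-] | intermediate
10 | α-methylene ketone: 7 with exocyclic C11=C20H2 | COc1ccc(cc1)[C@@H]1O[C@H](C=C)[C@]2(C)C(=O)C(=C)CC[C@@H]2O1 | intermediate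
11 | allylic alcohol: C10 carbinol (epimers) with C11=C20H2 | COc1ccc(cc1)[C@@H]1O[C@H](C=C)[C@]2(C)C(O)C(=C)CC[C@@H]2O1 | intermediate
12 | primary allylic alcohol: C20H2OH on C11, C10=C11 olefin (cyclohexene fragment) | COc1ccc(cc1)[C@@H]1O[C@H](C=C)[C@]2(C)C=C(CO)CC[C@@H]2O1 | intermediate
13 | L-erythrulose, (S)-1,3,4-trihydroxybutan-2-one | OCC(=O)[C@@H](O)CO | starting material
14 | 3,4-O-isopropylidene-L-erythrulose | CC1(C)OC[C@H](O1)C(=O)CO | intermediate
15 | 1-O-(tert-butyldiphenylsilyl)-3,4-O-isopropylidene-L-erythrulose | CC1(C)OC[C@H](O1)C(=O)CO[Si](c1ccccc1)(c1ccccc1)C(C)(C)C | intermediate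
16 | methyl (3R)-4-(tert-butyldiphenylsilyloxy)-3-[(4S)-2,2-dimethyl-1,3-dioxolan-4-yl]-3-hydroxy-2-methylbutanoate, C17 epimers | COC(=O)C(C)[C@@](O)(CO[Si](c1ccccc1)(c1ccccc1)C(C)(C)C)[C@@H]1COC(C)(C)O1 | intermediate
17 | lactone diol as C17-epimer mixture | CC(C)(C)[Si](c1ccccc1)(c1ccccc1)OC[C@@]1(O)[C@H](CO)OC(=O)C1C | intermediate
18 | (3R,4R,5S)-4-[(tert-butyldiphenylsilyloxy)methyl]-4-hydroxy-5-(hydroxymethyl)-3-methyloxolan-2-one (C6H2OH, 8-OH and C18 mutually cis) | CC(C)(C)[Si](c1ccccc1)(c1ccccc1)OC[C@@]1(O)[C@H](CO)OC(=O)[C@@H]1C | intermediate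
19 | lactone aldehyde: 18 with C6 = CHO | CC(C)(C)[Si](c1ccccc1)(c1ccccc1)OC[C@@]1(O)[C@H](C=O)OC(=O)[C@@H]1C | intermediate
20 | (3R,4R,5S)-4-[(tert-butyldiphenylsilyloxy)methyl]-4-hydroxy-5-[(Z)-2-iodoprop-1-enyl]-3-methyloxolan-2-one | CC(C)(C)[Si](c1ccccc1)(c1ccccc1)OC[C@@]1(O)[C@H](/C=C(/C)I)OC(=O)[C@@H]1C | intermediate
21 | B-alkyl-9-BBN borane of 12 (boron on C4; C20-O-BBN borinate) | COc1ccc(cc1)[C@@H]1O[C@H](CCB3C4CCCC3CCC4)[C@]2(C)C=C(COB3C4CCCC3CCC4)CC[C@@H]2O1 | intermediate
22 | seco-diol: C4–C5 joined, Z-C5=C6, C20-OH, 8-OH, C9-OTBDPS | COc1ccc(cc1)[C@@H]1O[C@H](CC/C(C)=C\[C@@H]3OC(=O)[C@H](C)[C@@]3(O)CO[Si](c4ccccc4)(c4ccccc4)C(C)(C)C)[C@]2(C)C=C(CO)CC[C@@H]2O1 | intermediate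
23 | seco-triol: 22 with free C9-OH | COc1ccc(cc1)[C@@H]1O[C@H](CC/C(C)=C\[C@@H]3OC(=O)[C@H](C)[C@@]3(O)CO)[C@]2(C)C=C(CO)CC[C@@H]2O1 | intermediate
24 | allylic bromide: 23 with C20-Br | COc1ccc(cc1)[C@@H]1O[C@H](CC/C(C)=C\[C@@H]3OC(=O)[C@H](C)[C@@]3(O)CO)[C@]2(C)C=C(CBr)CC[C@@H]2O1 | intermediate
25 | bromo aldehyde: 24 with C9 = CHO | COc1ccc(cc1)[C@@H]1O[C@H](CC/C(C)=C\[C@@H]3OC(=O)[C@H](C)[C@@]3(O)C=O)[C@]2(C)C=C(CBr)CC[C@@H]2O1 | intermediate
26 | allylchromium(III) dichloride from 25 (Cr on C20) | COc1ccc(cc1)[C@@H]1O[C@H](CC/C(C)=C\[C@@H]3OC(=O)[C@H](C)[C@@]3(O)C=O)[C@]2(C)C=C(C[Cr](Cl)Cl)CC[C@@H]2O1 | intermediate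
27 | macrocyclic acetal diol: trans-fused ten-membered ring, C11=C20H2, 9-OH anti to C1 across C9–C10, 8-OH, O2/O14 acetal | C=C1CC[C@H](O3)[C@@]2(C)[C@H]1[C@@H](O)[C@@]1(O)[C@H](/C=C(/C)CC[C@H]2O[C@H]3c2ccc(OC)cc2)OC(=O)[C@@H]1C | intermediate
28 | tetraol: 2,8,9,14-tetrahydroxy compound | C=C1CC[C@H](O)[C@@]2(C)[C@H]1[C@@H](O)[C@@]1(O)[C@H](/C=C(/C)CC[C@H]2O)OC(=O)[C@@H]1C | intermediate
29 | CNP0187723.2 | C=C1CC[C@H](OC(C)=O)[C@@]2(C)[C@H]1[C@@H](OC(C)=O)[C@@]1(O)[C@H](/C=C(/C)CC[C@H]2OC(C)=O)OC(=O)[C@@H]1C | target

Total step count: 20. Longest linear sequence: 14 steps (steps 1–7, then 14–20).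

Steps most likely to fail

Step 18. Oligomerisation may outrun ring closure, or the aldehyde may be delivered to the α-face of C10 and give the cis ring fusion. The fallback reverses the order of the two unions, making C9–C10 intermolecularly and closing the ten-membered ring at C4–C5. It sets out from 12 and 20. Compound 12 would be brominated (NBS/Me2S) to the allylic bromide F1. Compound 20 would be desilylated (TBAF/AcOH) to the vinyl iodide diol F2 and oxidised (Dess–Martin) to the hydroxy aldehyde F3. Nickel-free CrCl2 would couple F1 and F3, the vinyl iodide being inert without Ni and the aldehyde approaching C10 on the convex β-face of the cis-fused acetal, to give the homoallylic alcohol F4. Hydroboration of the monosubstituted vinyl group of F4 with disiamylborane, then Pd(dppf)Cl2/AsPh3/Cs2CO3 at high dilution (intramolecular B-alkyl Suzuki–Miyaura coupling), would close the ring and come back to the route at 27.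

Step 11. Under DBU the β-hydroxy lactone may open by retro-aldol cleavage and scramble C7/C8, or the equilibrium may not favour the wanted C17 epimer enough. The fallback replaces thermodynamic control by kinetic protonation. It sets out from 17, which would be carried as the epimer mixture through the Dess–Martin oxidation (aldehyde epimer mixture F5) and the Stork–Zhao olefination (vinyl iodide epimer mixture F6). F6 would then be converted into its alkoxide–enolate dianion (LiHMDS, 2.3 equiv, THF, −78 °C) and protonated with 2,6-di-tert-butylphenol, the proton arriving anti to the solvated C8 lithium alkoxide, to come back to the route at 20.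

Step 7. The 1,3-transposition may stop at an unfavourable equilibrium, or the allyl perrhenate may ionise with acetal cleavage or skeletal rearrangement. The fallback moves the oxygen by two substitutions instead of a sigmatropic shift. It sets out from 11: MsCl, LiCl and s-collidine in DMF would give the rearranged primary allylic chloride F7 (SN2′ and allylic equilibration towards the trisubstituted olefin). CsOAc in DMF would give the primary allylic acetate F8, and K2CO3 in MeOH would come back to the route at 12.

Further compounds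
F1 | step 18 | allylic bromide from 12 (C20-Br, vinyl intact) | COc1ccc(cc1)[C@@H]1O[C@H](C=C)[C@]2(C)C=C(CBr)CC[C@@H]2O1
F2 | step 18 | vinyl iodide diol from 20 (free C9-OH) | OC[C@@]1(O)[C@H](/C=C(/C)I)OC(=O)[C@@H]1C
F3 | step 18 | vinyl iodide hydroxy aldehyde (C9 = CHO) | O=C[C@@]1(O)[C@H](/C=C(/C)I)OC(=O)[C@@H]1C
F4 | step 18 | intermolecular allylation product (C9–C10 formed, C11=C20H2, vinyl and vinyl iodide intact) | C=C1CC[C@H](O3)[C@@]([C@@H](C=C)O[C@H]3c2ccc(OC)cc2)(C)[C@H]1[C@@H](O)[C@@]1(O)[C@H](/C=C(/C)I)OC(=O)[C@@H]1C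
F5 | step 11 | lactone aldehyde as C17-epimer mixture | CC(C)(C)[Si](c1ccccc1)(c1ccccc1)OC[C@@]1(O)[C@H](C=O)OC(=O)C1C
F6 | step 11 | (Z)-vinyl iodide lactone as C17-epimer mixture | CC(C)(C)[Si](c1ccccc1)(c1ccccc1)OC[C@@]1(O)[C@H](/C=C(/C)I)OC(=O)C1C
F7 | step 7 | primary allylic chloride (C20-Cl, C10=C11) | COc1ccc(cc1)[C@@H]1O[C@H](C=C)[C@]2(C)C=C(CCl)CC[C@@H]2O1
F8 | step 7 | primary allylic acetate (C20-OAc, C10=C11) | COc1ccc(cc1)[C@@H]1O[C@H](C=C)[C@]2(C)C=C(COC(C)=O)CC[C@@H]2O1
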